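Everything rests on cutting ring B at two adjacent carbons at once: the crowded diaryl ether bond at C6 and the carboxyl bond at C1. Together with the C2 oxygen they form a contiguous C6(OAr)–C1(CO2H)–C2(O) triad, the substitution pattern left when a nucleophile and an electrophile add across a 3-alkoxybenzyne. In a single operation the ring A phenoxide attacks C6 of the aryne and CO2 captures the C1 carbanion, so no coupling between two 2,6-disubstituted partners is needed. The precursor is an ortho-silylaryl triflate of ring B (C1 SiMe3, C6 OTf, C2 OMOM, C3 prenyl), paired with a MOM/TIPS-protected ring A phenol. Desilylation, acetylation and MOM cleavage complete the target.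

Key step: step 12

Assumption: the target has no stereocentre and its only alkene carries two identical methyl groups, so no stereocontrol is needed; ring B is numbered C1 (CO2H), C2 (OH), C3 (prenyl), C6 (OAr) throughout, also in its precursors.

Step 1
Reactants: 1 4-bromoresorcinol (4-bromobenzene-1,3-diol)
Product: 2 4-bromo-3-hydroxyphenyl N,N-diethylcarbamate
Conditions: Et2NCOCl (1.0 equiv), K2CO3 (1.1 equiv), MeCN, 60 °C
Reagents that add atoms: N,N-diethylcarbamoyl chloride, CCN(CC)C(=O)Cl
Why: Site-selective O-carbamoylation of a phenoxide, in which the hydroxyl para to bromine is open and gives the better nucleophile while the one ortho to bromine is shielded and deactivated, the same preference that governs mono-tosylation and mono-benzylation of this diol.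

Step 2
Reactants: 2 4-bromo-3-hydroxyphenyl N,N-diethylcarbamate
Product: 3 4-bromo-3-(methoxymethoxy)phenyl N,N-diethylcarbamate
Conditions: MOMCl, iPr2NEt, CH2Cl2, 0 °C → rt
Reagents that add atoms: chloromethyl methyl ether, COCCl
Why: Standard MOM protection (O-alkylation of the remaining phenol under amine base), to which carbamate and aryl bromide are inert.

Step 3
Reactants: 3 4-bromo-3-(methoxymethoxy)phenyl N,N-diethylcarbamate
Product: 5 4-bromo-3-(methoxymethoxy)-2-(trimethylsilyl)phenyl N,N-diethylcarbamate, via 2-lithio carbamate 4 (not isolated)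
Conditions: Me3SiCl (2 equiv), then LiN(iPr)2 (1.3 equiv), THF, −78 °C (in situ quench)
Reagents that add atoms: chlorotrimethylsilane, C[Si](C)(C)Cl
Why: Directed ortho metalation at the C–H between the two cooperating directing groups (future C1 of ring B), where an amide base spares the C–Br bond and the silyl chloride already present traps the aryllithium before anionic ortho-Fries rearrangement or halogen dance can start.

Step 4
Reactants: 5 4-bromo-3-(methoxymethoxy)-2-(trimethylsilyl)phenyl N,N-diethylcarbamate; 6 prenyl bromide (1-bromo-3-methylbut-2-ene)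
Product: 8 3-(methoxymethoxy)-4-(3-methylbut-2-enyl)-2-(trimethylsilyl)phenyl N,N-diethylcarbamate, via 4-lithio carbamate 7 (not isolated)
Conditions: n-BuLi (1.05 equiv), THF, −78 °C; CuBr·SMe2 (20 mol %), then 6, −78 → 0 °C
Reagents that add atoms: prenyl bromide 6, CC(C)=CCBr
Why: Bromine–lithium exchange outruns attack on the hindered carbamate at −78 °C, and copper-assisted allylic substitution of the OMOM-chelated aryllithium at the primary carbon of 6 (SN2 rather than SN2′ for steric reasons) should give the linear prenyl arene, after which the doubly activated ArCH2 meets no strong base.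

Step 5
Reactants: 8 3-(methoxymethoxy)-4-(3-methylbut-2-enyl)-2-(trimethylsilyl)phenyl N,N-diethylcarbamate
Product: 9 3-(methoxymethoxy)-4-(3-methylbut-2-enyl)-2-(trimethylsilyl)phenol
Conditions: LiAlH4 (3 equiv), THF, 0 °C → reflux; aq. potassium sodium tartrate work-up
Reagents that add atoms: none
Why: Reductive cleavage of an aryl carbamate by hydride releases the phenoxide under non-acidic conditions, so the protodesilylation-prone C–SiMe3 bond, the MOM acetal and the trisubstituted alkene should all survive.

Step 6
Reactants: 9 3-(methoxymethoxy)-4-(3-methylbut-2-enyl)-2-(trimethylsilyl)phenol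
Product: 10 3-(methoxymethoxy)-4-(3-methylbut-2-enyl)-2-(trimethylsilyl)phenyl trifluoromethanesulfonate
Conditions: Tf2O, pyridine, CH2Cl2, 0 °C
Reagents that add atoms: trifluoromethanesulfonic anhydride, O=S(=O)(OS(=O)(=O)C(F)(F)F)C(F)(F)F
Why: O-Triflation of an ortho-silylphenol, the usual last step towards ortho-silylaryl triflates, with pyridine buffering the acid so that MOM and prenyl are not touched.

Step 7
Reactants: 11 2-methoxy-4-methylphenol (creosol)
Product: 12 2-hydroxy-3-methoxy-5-methylbenzaldehyde
Conditions: MgCl2, Et3N, (CH2O)n, MeCN, reflux; 1 M HCl work-up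
Reagents that add atoms: paraformaldehyde (reacts as formaldehyde), C=O
Why: Casnati–Skattebøl ortho-formylation of the magnesium phenoxide, which can only go to the single free ortho position because the para position carries the methyl group.

Step 8
Reactants: 12 2-hydroxy-3-methoxy-5-methylbenzaldehyde
Product: 13 2,3-dihydroxy-5-methylbenzaldehyde
Conditions: BBr3, CH2Cl2, −78 °C → rt; H2O
Reagents that add atoms: none
Why: Lewis-acid aryl methyl ether cleavage, well established for ortho-vanillin-type aldehydes, frees the catechol without harming the formyl group.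

Step 9
Reactants: 13 2,3-dihydroxy-5-methylbenzaldehyde
Product: 15 2-hydroxy-3-(methoxymethoxy)-5-methylbenzaldehyde, via disodium catecholate 14 (not isolated)
Conditions: NaH (2.2 equiv), DMF, 0 °C; MOMCl (1.0 equiv), 0 °C → rt; aq. NH4Cl
Reagents that add atoms: chloromethyl methyl ether, COCCl
Why: Regioselective mono-O-alkylation of a catecholate dianion, in which the 2-oxide is delocalised into and chelated with the formyl group, so the 3-oxide is the stronger nucleophile and takes the single equivalent of MOMCl.

Step 10
Reactants: 15 2-hydroxy-3-(methoxymethoxy)-5-methylbenzaldehyde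
Product: 16 2-(hydroxymethyl)-6-(methoxymethoxy)-4-methylphenol
Conditions: NaBH4, MeOH, 0 °C; aq. NH4Cl
Reagents that add atoms: none
Why: Borohydride reduction of the aldehyde to the benzylic alcohol under conditions that leave the MOM acetal untouched.

Step 11
Reactants: 16 2-(hydroxymethyl)-6-(methoxymethoxy)-4-methylphenol
Product: 17 2-(methoxymethoxy)-4-methyl-6-[(triisopropylsilyloxy)methyl]phenol
Conditions: iPr3SiCl (1.05 equiv), imidazole, CH2Cl2/DMF, 0 °C → rt
Reagents that add atoms: chlorotriisopropylsilane, CC(C)[Si](Cl)(C(C)C)C(C)C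
Why: Chemoselective silylation of the primary alcohol of a salicyl alcohol, since the bulky silyl chloride reacts far more slowly with the doubly flanked, hydrogen-bonded phenol.

Step 12
Reactants: 10 3-(methoxymethoxy)-4-(3-methylbut-2-enyl)-2-(trimethylsilyl)phenyl trifluoromethanesulfonate; 17 2-(methoxymethoxy)-4-methyl-6-[(triisopropylsilyloxy)methyl]phenol; 18 carbon dioxide
Product: 23 6-{2-(methoxymethoxy)-4-methyl-6-[(triisopropylsilyloxy)methyl]phenoxy}-2-(methoxymethoxy)-3-(3-methylbut-2-enyl)benzoic acid, via potassium phenoxide 19 (not isolated), via aryne 20 (not isolated), via arylpotassium 21 (not isolated), via potassium carboxylate 22 (not isolated)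
Conditions: 17, KH (1.05 equiv), THF, 0 °C; then 10 (1.3 equiv), KF (1.5 equiv), 18-crown-6, CO2 (10 bar), THF, −20 °C → rt; cold 0.5 M HCl to pH 4
Reagents that add atoms: carbon dioxide 18, O=C=O
Why: Proposed new method: desilylation of C1 by fluoride with expulsion of triflate from C6 unmasks aryne 20; the electronegative OMOM substituent on C2 makes C6 the more electrophilic and also the less crowded aryne terminus, so the oxygen of 19 should bond there and leave a carbanion on C1 that is stabilised inductively by its two oxygen-bearing neighbours (21). Because 19 is made beforehand with KH (the conjugate acid escapes as gas) and THF is used instead of acetonitrile, nothing more acidic than the solvent is present, and dissolved CO2 under pressure should be the fastest electrophile for 21, giving 22 and, after gentle acidification, acid 23. Nearest precedents in type are anthranilic acid synthesis from an aryne, an amine and CO2 under KF/18-crown-6 and diaryl ether synthesis from phenols and ortho-silylaryl triflates with CsF, whereas interception by CO2 after addition of an anionic oxygen nucleophile has not been demonstrated. No ring is closed and no stereocentre is formed. The step needs regioselectivity (O to C6, C to C1), which the C2 alkoxy group provides, and chemoselectivity for carboxylation over proton capture, over ene reaction at a prenyl group and over fluoride attack on the silyl ether, which CO2 pressure, low temperature, a bare excess of KF and the bulk of the triisopropylsilyl group are meant to provide. Late loss of the TIPS group would be harmless because step 13 removes it anyway.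

Step 13
Reactants: 23 6-{2-(methoxymethoxy)-4-methyl-6-[(triisopropylsilyloxy)methyl]phenoxy}-2-(methoxymethoxy)-3-(3-methylbut-2-enyl)benzoic acid
Product: 24 6-[2-(hydroxymethyl)-6-(methoxymethoxy)-4-methylphenoxy]-2-(methoxymethoxy)-3-(3-methylbut-2-enyl)benzoic acid
Conditions: Bu4NF (3 equiv), THF, 0 °C → rt; 0.5 M HCl to pH 4
Reagents that add atoms: none
Why: Fluoride-driven silyl ether cleavage, to which the MOM acetals, the prenyl group and the carboxylate are indifferent.

Step 14
Reactants: 24 6-[2-(hydroxymethyl)-6-(methoxymethoxy)-4-methylphenoxy]-2-(methoxymethoxy)-3-(3-methylbut-2-enyl)benzoic acid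
Product: 25 6-[2-(acetoxymethyl)-6-(methoxymethoxy)-4-methylphenoxy]-2-(methoxymethoxy)-3-(3-methylbut-2-enyl)benzoic acid
Conditions: Ac2O (1.5 equiv), pyridine, 4-(dimethylamino)pyridine (5 mol %), CH2Cl2, 0 °C → rt; aqueous work-up at pH 4
Reagents that add atoms: acetic anhydride, CC(=O)OC(C)=O
Why: Nucleophile-catalysed O-acetylation of the only free hydroxyl group, both phenols still being masked and the doubly flanked C1 carboxyl being too hindered for productive acyl transfer or eight-membered lactonisation, so that it returns as the free acid on work-up.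

Step 15
Reactants: 25 6-[2-(acetoxymethyl)-6-(methoxymethoxy)-4-methylphenoxy]-2-(methoxymethoxy)-3-(3-methylbut-2-enyl)benzoic acid
Product: 26 7-O-acetylsecopenicillide C
Conditions: ZnBr2 (2.5 equiv), n-PrSH (5 equiv), CH2Cl2, 0 °C, 10–15 min
Reagents that add atoms: none
Why: Thiol-assisted Lewis-acid cleavage of aryl MOM ethers, in which zinc activates the acetal and the soft thiol carries off the methoxymethyl cation within minutes in a non-protic, alcohol-free medium, so chroman formation from the prenyl group and solvolysis of the acetate should not compete.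

Compound list
1 | 4-bromoresorcinol (4-bromobenzene-1,3-diol) | Oc1ccc(Br)c(O)c1 | starting material
2 | 4-bromo-3-hydroxyphenyl N,N-diethylcarbamate | CCN(CC)C(=O)Oc1ccc(Br)c(O)c1 | intermediate
3 | 4-bromo-3-(methoxymethoxy)phenyl N,N-diethylcarbamate | CCN(CC)C(=O)Oc1ccc(Br)c(OCOC)c1 | intermediate
4 | 4-bromo-2-lithio-3-(methoxymethoxy)phenyl N,N-diethylcarbamate (not isolated) | CCN(CC)C(=O)Oc1ccc(Br)c(OCOC)c1[Li] | intermediate
5 | 4-bromo-3-(methoxymethoxy)-2-(trimethylsilyl)phenyl N,N-diethylcarbamate | CCN(CC)C(=O)Oc1ccc(Br)c(OCOC)c1[Si](C)(C)C | intermediate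
6 | prenyl bromide (1-bromo-3-methylbut-2-ene) | CC(C)=CCBr | starting material
7 | 4-lithio-3-(methoxymethoxy)-2-(trimethylsilyl)phenyl N,N-diethylcarbamate (not isolated) | CCN(CC)C(=O)Oc1ccc([Li])c(OCOC)c1[Si](C)(C)C | intermediate
8 | 3-(methoxymethoxy)-4-(3-methylbut-2-enyl)-2-(trimethylsilyl)phenyl N,N-diethylcarbamate | CCN(CC)C(=O)Oc1ccc(CC=C(C)C)c(OCOC)c1[Si](C)(C)C | intermediate
9 | 3-(methoxymethoxy)-4-(3-methylbut-2-enyl)-2-(trimethylsilyl)phenol | Oc1ccc(CC=C(C)C)c(OCOC)c1[Si](C)(C)C | intermediate
10 | 3-(methoxymethoxy)-4-(3-methylbut-2-enyl)-2-(trimethylsilyl)phenyl trifluoromethanesulfonate | COCOc1c(CC=C(C)C)ccc(OS(=O)(=O)C(F)(F)F)c1[Si](C)(C)C | intermediate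
11 | 2-methoxy-4-methylphenol (creosol) | COc1cc(C)ccc1O | starting material
12 | 2-hydroxy-3-methoxy-5-methylbenzaldehyde | COc1cc(C)cc(C=O)c1O | intermediate
13 | 2,3-dihydroxy-5-methylbenzaldehyde | Cc1cc(O)c(O)c(C=O)c1 | intermediate
14 | disodium 3-formyl-5-methylbenzene-1,2-diolate (not isolated) | Cc1cc([O-])c([O-])c(C=O)c1.[Na+].[Na+] | intermediate
15 | 2-hydroxy-3-(methoxymethoxy)-5-methylbenzaldehyde | COCOc1cc(C)cc(C=O)c1O | intermediate
16 | 2-(hydroxymethyl)-6-(methoxymethoxy)-4-methylphenol | COCOc1cc(C)cc(CO)c1O | intermediate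
17 | 2-(methoxymethoxy)-4-methyl-6-[(triisopropylsilyloxy)methyl]phenol | COCOc1cc(C)cc(CO[Si](C(C)C)(C(C)C)C(C)C)c1O | intermediate
18 | carbon dioxide | O=C=O | starting material
19 | potassium 2-(methoxymethoxy)-4-methyl-6-[(triisopropylsilyloxy)methyl]phenoxide (not isolated) | COCOc1cc(C)cc(CO[Si](C(C)C)(C(C)C)C(C)C)c1[O-].[K+] | intermediate
20 | 3-(methoxymethoxy)-4-(3-methylbut-2-enyl)benzyne (not isolated) | COCOC1=C(CC=C(C)C)C=CC#C1 | intermediate
21 | ring B C1 arylpotassium: potassium 2-{2-(methoxymethoxy)-4-methyl-6-[(triisopropylsilyloxy)methyl]phenoxy}-6-(methoxymethoxy)-5-(3-methylbut-2-enyl)phenide (not isolated) | COCOc1c(CC=C(C)C)ccc(Oc2c(CO[Si](C(C)C)(C(C)C)C(C)C)cc(C)cc2OCOC)[c-]1.[K+] | intermediate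
22 | potassium salt of acid 23 (not isolated) | COCOc1c(CC=C(C)C)ccc(Oc2c(CO[Si](C(C)C)(C(C)C)C(C)C)cc(C)cc2OCOC)c1C(=O)[O-].[K+] | intermediate
23 | 6-{2-(methoxymethoxy)-4-methyl-6-[(triisopropylsilyloxy)methyl]phenoxy}-2-(methoxymethoxy)-3-(3-methylbut-2-enyl)benzoic acid | COCOc1c(CC=C(C)C)ccc(Oc2c(CO[Si](C(C)C)(C(C)C)C(C)C)cc(C)cc2OCOC)c1C(=O)O | intermediate
24 | 6-[2-(hydroxymethyl)-6-(methoxymethoxy)-4-methylphenoxy]-2-(methoxymethoxy)-3-(3-methylbut-2-enyl)benzoic acid | COCOc1c(CC=C(C)C)ccc(Oc2c(CO)cc(C)cc2OCOC)c1C(=O)O | intermediate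
25 | 6-[2-(acetoxymethyl)-6-(methoxymethoxy)-4-methylphenoxy]-2-(methoxymethoxy)-3-(3-methylbut-2-enyl)benzoic acid | COCOc1c(CC=C(C)C)ccc(Oc2c(COC(C)=O)cc(C)cc2OCOC)c1C(=O)O | intermediate
26 | 7-O-acetylsecopenicillide C, 6-[2-(acetoxymethyl)-6-hydroxy-4-methylphenoxy]-2-hydroxy-3-(3-methylbut-2-enyl)benzoic acid | CC(=O)OCc1cc(C)cc(O)c1Oc1ccc(CC=C(C)C)c(O)c1C(=O)O | target

Total step count: 15. Longest linear sequence: 10 steps (steps 1–6, then 12–15). The ring A branch (steps 7–11) is convergent.

Steps most likely to fail

1. Step 12, the one new method.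
- What may go wrong: proton capture by the C1 carbanion before it meets CO2; reversible masking of the phenoxide as its carbonate under pressure; transfer of the silyl group from the benzylic to the phenolic oxygen; ene reaction of the aryne at a prenyl group.
- Fallback with known chemistry: it sets out from 10 and 17. The fluoride-induced O-arylation is run without CO2 (CsF, MeCN, rt), the phenol itself supplying the C1 proton. This should give 1-{2-(methoxymethoxy)-4-methyl-6-[(triisopropylsilyloxy)methyl]phenoxy}-3-(methoxymethoxy)-4-(3-methylbut-2-enyl)benzene F1.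
- The C1–H, flanked by OMOM and OAr, is then removed by directed ortho metalation (n-BuLi, THF, −78 → −20 °C) to give the C1-lithio diaryl ether F2. Quenching with CO2 gas and acidification rejoin the route at 23.

2. Step 15.
- What may go wrong: acid-induced cyclisation of the prenyl group onto the freed C2 phenol; ionisation or thiolysis at the benzylic acetate; incomplete cleavage of the ring A acetal.
- Fallback with the order of events reversed: it sets out from 24. Both MOM groups are removed while no ester is present, with dilute HCl in MeOH at rt, the standard treatment for prenylated phenols. This should give secopenicillide C, 2-hydroxy-6-[2-hydroxy-6-(hydroxymethyl)-4-methylphenoxy]-3-(3-methylbut-2-enyl)benzoic acid F3.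
- The primary benzylic alcohol alone is then acetylated with vinyl acetate and immobilised Candida antarctica lipase B in tert-butyl methyl ether. This biocatalyst acylates aliphatic alcohols and leaves phenols alone. The sequence arrives at 26 and bypasses 25.

3. Step 1.
- What may go wrong: poor discrimination between the two hydroxyl groups and over-carbamoylation.
- Fallback by a sulfonate relay: it sets out from 1. The established mono-tosylation at the oxygen para to bromine (TsCl, K2CO3, acetone, reflux) should give 4-bromo-3-hydroxyphenyl 4-methylbenzenesulfonate F4.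
- MOMCl/iPr2NEt then gives 4-bromo-3-(methoxymethoxy)phenyl 4-methylbenzenesulfonate F5, and KOH in aqueous EtOH at reflux frees 4-bromo-3-(methoxymethoxy)phenol F6.
- Carbamoylation of this single phenol (Et2NCOCl, K2CO3, MeCN) rejoins the route at 3.

Further compounds
F1 | step 12 | 1-{2-(methoxymethoxy)-4-methyl-6-[(triisopropylsilyloxy)methyl]phenoxy}-3-(methoxymethoxy)-4-(3-methylbut-2-enyl)benzene | COCOc1cc(Oc2c(CO[Si](C(C)C)(C(C)C)C(C)C)cc(C)cc2OCOC)ccc1CC=C(C)C
F2 | step 12 | C1-lithio diaryl ether (F1 lithiated between OMOM and OAr) | COCOc1c(CC=C(C)C)ccc(Oc2c(CO[Si](C(C)C)(C(C)C)C(C)C)cc(C)cc2OCOC)c1[Li]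
F3 | step 15 | secopenicillide C, 2-hydroxy-6-[2-hydroxy-6-(hydroxymethyl)-4-methylphenoxy]-3-(3-methylbut-2-enyl)benzoic acid | Cc1cc(O)c(Oc2ccc(CC=C(C)C)c(O)c2C(=O)O)c(CO)c1
F4 | step 1 | 4-bromo-3-hydroxyphenyl 4-methylbenzenesulfonate | Cc1ccc(cc1)S(=O)(=O)Oc1ccc(Br)c(O)c1
F5 | step 1 | 4-bromo-3-(methoxymethoxy)phenyl 4-methylbenzenesulfonate | Cc1ccc(cc1)S(=O)(=O)Oc1ccc(Br)c(OCOC)c1
F6 | step 1 | 4-bromo-3-(methoxymethoxy)phenol | COCOc1cc(O)ccc1Br
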